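## Retrosynthetic overview

1. 9 ⇐ 8: the oxirane (last ring) by catalyst-controlled epoxidation of the trisubstituted alkene of a cyclohexadiene.
2. 8 ⇐ 7: the trans hydroxy/benzoyloxy pair by anti-SN2′ opening of an oxygen-bridged diene with benzoate.
3. 7 ⇐ 5: ester reduction and benzoylation in one flask.
4. 5 ⇐ 3: key step, an enantioselective Favorskii ring contraction of a meso dibromoketone (seven- to six-membered carbocycle, the carbonyl carbon extruded as the exocyclic carbon).
5. 3 ⇐ 1 + 2: [4+3] cycloaddition. Ring order: oxa-bridged cycloheptenone, then oxanorbornadiene, then cyclohexadiene, then oxirane.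

**Assumption:** the target is taken exactly as its SMILES defines it (oxirane oxygen trans to the free hydroxyl and cis to the ring benzoate); the sense of induction in step 2 is not assigned in advance; where the sense of induction of a catalyst is only predicted by model (steps 4 and 5), the antipodal catalyst is used if the observed sense is the opposite.

## Route

**Step 1**
Reactants: 1 furan; 2 1,1,3,3-tetrabromoacetone
Product: 3 meso-(1R,2S,4R,5S)-2,4-dibromo-8-oxabicyclo[3.2.1]oct-6-en-3-one
Conditions: Zn–Cu couple (1.1 equiv), B(OEt)3 (1.2 equiv), furan (5 equiv), THF, 0 °C to rt; cis isomer crystallised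
Reagents that add atoms: none
Why: Zinc removes two bromines from 2 to give the 1,3-dibromo-2-oxyallyl cation, which adds to furan in a Hoffmann [4+3] cycloaddition whose compact transition state places both bromines cis, so the product is the achiral meso ketone.

**Step 2**
Reactants: 3 meso-(1R,2S,4R,5S)-2,4-dibromo-8-oxabicyclo[3.2.1]oct-6-en-3-one
Product: 5 methyl (1S,4R)-7-oxabicyclo[2.2.1]hepta-2,5-diene-2-carboxylate, via bromocyclopropanone 4 (not isolated)
Conditions: MeOH (3 equiv), Cs2CO3 (2.5 equiv, solid), N-[4-(trifluoromethyl)benzyl]cinchoninium or -cinchonidinium bromide (10 mol%, the pseudoenantiomer that furnishes 5), toluene, −40 °C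
Reagents that add atoms: methanol, CO
Why: Proposed new method: a catalytic, enantioselective, desymmetrizing Favorskii ring contraction in which the chiral ammonium ion pair (free C9–OH hydrogen-bonded to the enolate oxygen) removes the enantiotopic C4–H of meso-3 (or selects one of the two equilibrating enantiomeric ammonium enolates), the enolate carbon displaces bromide at C2 with inversion inside the ion pair to give cyclopropanone 4 in the enantiodetermining step, and methanol then adds to the strained carbonyl and the adduct fragments with loss of the C4 bromide, so that the carboxyl carbon stays on C4, C2=C4 becomes the ring alkene, the seven-membered carbocycle contracts to the six-membered one and the S bridgehead ends up next to the ester; closest known chemistry is the Favorskii rearrangement of α,α′-dibromoketones to α,β-unsaturated esters with achiral alkoxide, and the cinchona phase-transfer Darzens reaction, where halide displacement inside a chiral ammonium ion pair sets the configuration.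

**Step 3**
Reactants: 5 methyl (1S,4R)-7-oxabicyclo[2.2.1]hepta-2,5-diene-2-carboxylate
Product: 7 [(1S,4R)-7-oxabicyclo[2.2.1]hepta-2,5-dien-2-yl]methyl benzoate, via diisobutylaluminium alkoxide 6 (not isolated)
Conditions: iBu2AlH (2.2 equiv), CH2Cl2, −78 °C; then pyridine (6 equiv), DMAP (0.1 equiv), BzCl (3 equiv), −78 to 0 °C; aq. KNaC4H4O6 work-up
Reagents that add atoms: benzoyl chloride, O=C(Cl)c1ccccc1; diisobutylaluminium hydride, CC(C)C[AlH]CC(C)C (its aluminium is held only in 6)
Why: iBu2AlH gives clean 1,2-reduction of the enoate to the allylic aluminium alkoxide 6, which is O-benzoylated in the same flask (in-flask acylation of an aluminium alkoxide, as in the Rychnovsky reductive acylation), so the acid-sensitive free alcohol is never handled and no stereocentre is touched.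

**Step 4**
Reactants: 7 [(1S,4R)-7-oxabicyclo[2.2.1]hepta-2,5-dien-2-yl]methyl benzoate
Product: 8 [(5R,6R)-5-(benzoyloxy)-6-hydroxycyclohexa-1,3-dien-1-yl]methyl benzoate
Conditions: [Rh(cod)Cl]2 (2.5 mol%), (R)-1-[(S)-2-(diphenylphosphino)ferrocenyl]ethyl-di-tert-butylphosphine (6 mol%), BzOH (3 equiv), Et3N (1.5 equiv), THF, 60 °C
Reagents that add atoms: benzoic acid, O=C(O)c1ccccc1
Why: In this Lautens-type rhodium-catalysed asymmetric ring opening the exo-bound metal inserts into the C4–O7 bond next to the unsubstituted alkene and benzoate attacks C6 anti to the metal (SN2′), which sets the benzoate-bearing centre trans to the retained C1 carbinol, while the ligand enantiomer (the one that gives (1R,2R) products from oxabenzonorbornadiene) is matched to cleave C4–O7 and not C1–O7.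

**Step 5**
Reactants: 8 [(5R,6R)-5-(benzoyloxy)-6-hydroxycyclohexa-1,3-dien-1-yl]methyl benzoate
Product: 9 [(1S,4R,5S,6R)-4-(benzoyloxy)-5-hydroxy-7-oxabicyclo[4.1.0]hept-2-en-6-yl]methyl benzoate
Conditions: 1,2:4,5-di-O-isopropylidene-β-L-erythro-2,3-hexodiulo-2,6-pyranose (enantiomer of the D-fructose-derived Shi ketone, 30 mol%), KHSO5 (as Oxone, 1.4 equiv), K2CO3, Bu4NHSO4 (cat.), MeCN–CH2(OMe)2–aq. Na2B4O7 buffer, 0 °C, 2 h
Reagents that add atoms: potassium peroxymonosulfate, [K+].[O-]S(=O)(=O)OO
Why: In this Shi asymmetric epoxidation the chiral dioxirane reacts only at the trisubstituted C1=C2 alkene of the diene (cis-disubstituted alkenes are poor substrates) and, by the spiro transition-state model calibrated on 1-phenylcyclohexene, the L-series ketone delivers oxygen to the face anti to the C6 hydroxyl, which sets both oxirane centres.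

## Compound list

1 | furan | c1ccoc1 | starting material
2 | 1,1,3,3-tetrabromoacetone (1,1,3,3-tetrabromopropan-2-one) | O=C(C(Br)Br)C(Br)Br | starting material
3 | meso-(1R,2S,4R,5S)-2,4-dibromo-8-oxabicyclo[3.2.1]oct-6-en-3-one (bromines cis, both anti to the oxygen bridge) | O=C1[C@@H](Br)[C@H]2C=C[C@H](O2)[C@H]1Br | intermediate
4 | bromocyclopropanone: 4-bromo-8-oxatricyclo[3.2.1.0(2,4)]oct-6-en-3-one (atoms numbered as in 3; carbonyl bridge anti to the oxygen bridge, Br on the carbon that was C4 of 3) | O=C1[C@H]2[C@H]3C=C[C@H](O3)[C@@]12Br | intermediate (not isolated)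
5 | methyl (1S,4R)-7-oxabicyclo[2.2.1]hepta-2,5-diene-2-carboxylate | COC(=O)C1=C[C@H]2C=C[C@@H]1O2 | intermediate
6 | diisobutyl{[(1S,4R)-7-oxabicyclo[2.2.1]hepta-2,5-dien-2-yl]methoxy}aluminium | CC(C)C[Al](CC(C)C)OCC1=C[C@H]2C=C[C@@H]1O2 | intermediate (not isolated)
7 | [(1S,4R)-7-oxabicyclo[2.2.1]hepta-2,5-dien-2-yl]methyl benzoate | O=C(OCC1=C[C@H]2C=C[C@@H]1O2)c1ccccc1 | intermediate
8 | [(5R,6R)-5-(benzoyloxy)-6-hydroxycyclohexa-1,3-dien-1-yl]methyl benzoate (trans) | O=C(OCC1=CC=C[C@@H](OC(=O)c2ccccc2)[C@@H]1O)c1ccccc1 | intermediate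
9 | [(1S,4R,5S,6R)-4-(benzoyloxy)-5-hydroxy-7-oxabicyclo[4.1.0]hept-2-en-6-yl]methyl benzoate (CNP0192269.6) | O=C(OC[C@]12O[C@H]1C=C[C@@H](OC(=O)c1ccccc1)[C@@H]2O)c1ccccc1 | target

## Count and risks

Total step count: 5. Longest linear sequence: 5 steps.

The three steps most likely to fail are step 2, step 4 and step 5.

Risk in step 2 (the proposed new step): the enolate of 3 may open the oxygen bridge by E1cB elimination and drift towards bromotropone-type products instead of closing the cyclopropanone; methanol may add in conjugate fashion to the strained enoate 5; the enantioselectivity may be low.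

Fallback for step 2 uses known chemistry only, sets out from 1 and comes back to the route at 8. Furan 1 and methyl propiolate (C#CC(=O)OC) undergo the known AlCl3-promoted Diels–Alder reaction (CH2Cl2, 0 °C, short contact time, cold aqueous quench) to give racemic methyl 7-oxabicyclo[2.2.1]hepta-2,5-diene-2-carboxylate F1. The conditions of step 3 turn it, through the racemic diisobutyl[(7-oxabicyclo[2.2.1]hepta-2,5-dien-2-yl)methoxy]aluminium F2 (not isolated), into racemic (7-oxabicyclo[2.2.1]hepta-2,5-dien-2-yl)methyl benzoate F3. This racemate is then submitted to the unchanged conditions of step 4, which now act as a regiodivergent parallel kinetic resolution, a behaviour known for racemic unsymmetrical oxabicyclic alkenes with this rhodium–ferrocenyl diphosphine catalyst family. The (1S,4R) enantiomer is opened at C4–O7 and gives 8. The (1R,4S) enantiomer is opened at C1–O7 and gives the regioisomer [(3R,4R)-4-(benzoyloxy)-3-hydroxycyclohexa-1,5-dien-1-yl]methyl benzoate F4, which is removed by chromatography. The ceiling is 50% of 8.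

Risk in step 4: ionisation of the primary allylic benzoate by the rhodium catalyst, cleavage of the wrong bridgehead C–O bond, and loss of water from 8 to an arene.

Fallback for step 4 sets out from 5 and comes back to the route at 8; the ring opening is run on a silyl ether that cannot ionise, and the primary benzoate is put on last. iBu2AlH (2.2 equiv, CH2Cl2, −78 °C) followed by aq. KNaC4H4O6 work-up turns 5, through alkoxide 6, into [(1S,4R)-7-oxabicyclo[2.2.1]hepta-2,5-dien-2-yl]methanol F5. TBSCl and imidazole in DMF give tert-butyl(dimethyl){[(1S,4R)-7-oxabicyclo[2.2.1]hepta-2,5-dien-2-yl]methoxy}silane F6. The catalyst, BzOH and Et3N of step 4 then give (1R,6R)-5-({[tert-butyl(dimethyl)silyl]oxy}methyl)-6-hydroxycyclohexa-2,4-dien-1-yl benzoate F7. HF·pyridine buffered with pyridine in THF at 0 °C frees (1R,6R)-6-hydroxy-5-(hydroxymethyl)cyclohexa-2,4-dien-1-yl benzoate F8. BzCl (1.05 equiv) with 2,4,6-collidine in CH2Cl2 at −40 °C acylates only the primary allylic hydroxyl and returns 8.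

Risk in step 5: delivery of oxygen to the face syn to the free hydroxyl, and benzoyl migration in the basic buffer.

Fallback for step 5 sets out from 8 and comes back to the route at 9, and replaces reagent control by substrate control. Et3SiOTf with 2,6-lutidine gives [(5R,6R)-5-(benzoyloxy)-6-[(triethylsilyl)oxy]cyclohexa-1,3-dien-1-yl]methyl benzoate F9. mCPBA with NaHCO3 in CH2Cl2 at 0 °C epoxidises the trisubstituted alkene anti to the pseudoaxial silyloxy group, which blocks its own face and cannot direct by hydrogen bonding. This gives [(1S,4R,5S,6S)-4-(benzoyloxy)-5-[(triethylsilyl)oxy]-7-oxabicyclo[4.1.0]hept-2-en-6-yl]methyl benzoate F10, whose C6 descriptor differs from that of 9 only because the silyl group changes the priorities. HF·pyridine buffered with pyridine in THF at 0 °C then frees 9.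

## Further compounds

F1 | step 2 | racemic methyl 7-oxabicyclo[2.2.1]hepta-2,5-diene-2-carboxylate | COC(=O)C1=CC2C=CC1O2
F2 | step 2 | racemic diisobutyl[(7-oxabicyclo[2.2.1]hepta-2,5-dien-2-yl)methoxy]aluminium (not isolated) | CC(C)C[Al](CC(C)C)OCC1=CC2C=CC1O2
F3 | step 2 | racemic (7-oxabicyclo[2.2.1]hepta-2,5-dien-2-yl)methyl benzoate | O=C(OCC1=CC2C=CC1O2)c1ccccc1
F4 | step 2 | [(3R,4R)-4-(benzoyloxy)-3-hydroxycyclohexa-1,5-dien-1-yl]methyl benzoate | O=C(OCC1=C[C@@H](O)[C@H](OC(=O)c2ccccc2)C=C1)c1ccccc1
F5 | step 4 | [(1S,4R)-7-oxabicyclo[2.2.1]hepta-2,5-dien-2-yl]methanol | OCC1=C[C@H]2C=C[C@@H]1O2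
F6 | step 4 | tert-butyl(dimethyl){[(1S,4R)-7-oxabicyclo[2.2.1]hepta-2,5-dien-2-yl]methoxy}silane | CC(C)(C)[Si](C)(C)OCC1=C[C@H]2C=C[C@@H]1O2
F7 | step 4 | (1R,6R)-5-({[tert-butyl(dimethyl)silyl]oxy}methyl)-6-hydroxycyclohexa-2,4-dien-1-yl benzoate | CC(C)(C)[Si](C)(C)OCC1=CC=C[C@@H](OC(=O)c2ccccc2)[C@@H]1O
F8 | step 4 | (1R,6R)-6-hydroxy-5-(hydroxymethyl)cyclohexa-2,4-dien-1-yl benzoate | OCC1=CC=C[C@@H](OC(=O)c2ccccc2)[C@@H]1O
F9 | step 5 | [(5R,6R)-5-(benzoyloxy)-6-[(triethylsilyl)oxy]cyclohexa-1,3-dien-1-yl]methyl benzoate | O=C(OCC1=CC=C[C@@H](OC(=O)c2ccccc2)[C@@H]1O[Si](CC)(CC)CC)c1ccccc1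
F10 | step 5 | [(1S,4R,5S,6S)-4-(benzoyloxy)-5-[(triethylsilyl)oxy]-7-oxabicyclo[4.1.0]hept-2-en-6-yl]methyl benzoate | O=C(OC[C@]12O[C@H]1C=C[C@@H](OC(=O)c1ccccc1)[C@@H]2O[Si](CC)(CC)CC)c1ccccc1
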